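The substrate charged stays in the closed flask in one form or another, and the two runs differ in one charge, the coupling partner, which makes that charge the candidate for limiting reagent.

| flask | substrate | coupling partner | remark | time |
|---|---|---|---|---|
| violet | 10 mM | 1.1 equiv | the very flask that is asked about, followed so far |  |
| grey | 10 mM | 0.74 equiv | run made earlier |  |
| flask | 10 mM | 1.10 equiv |  | 15 min |

| violet: time / min | violet: product / % | grey: time / min | grey: product / % |
|---|---|---|---|
| 2.00 | 30.5 | 0.250 | 0.6 |
| 4.00 | 38.7 | 0.833 | 10.2 |
| 5.00 | 38.6 | 1.33 | 14.8 |
| 8.00 | 40.8 | 2.00 | 19.3 |
| 10.0 | 39.3 | 3.00 | 21.1 |

(standard deviation of a reading: 1 percentage point)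

- gamma: change nothing and wait 15 min more
- epsilon: at 15 min add coupling partner, 50.0% of the amount charged, then wait 15 min
- alpha: at 15 min take out 90% of the product then present, then wait 15 min
- delta: at 15 min add substrate, 50.0% of the amount charged, then wait 15 min

- product that was removed still counts
- additions bring no volume worth counting

- product, in percent of the substrate first charged, at 15 min
- what to do for the largest gain in product; "none" if nothing gains more than 2 percentage points (gamma / epsilon / alpha / delta / none)
- product present, with what was taken out counted in, in percent of the substrate first charged, after gamma
- product present, with what was taken out counted in, in percent of the substrate first charged, after alpha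

From 4.00 min on, the violet run stands flat, and replacing that stretch by its mean gives 39.4%. The grey run, with 0.74 equiv of partner against 1.1 equiv, last reads 21.1%. The straight line between these two points has a slope of 0.507: this is the marginal yield, the product gained per equivalent of coupling partner charged, as a fraction of the substrate charge.

This reckoning then takes the settings in turn. Waiting (gamma) is judged from the violet run, which rises 0.6 percentage points from 4.00 min to 10.0 min against a scatter of 1 point, so no gain is reckoned and the flask is reckoned near 39.4% at 15 min. Removal (alpha) adds no partner, so the count is reckoned at 39.4%. Extra substrate (delta) adds no partner either, so the reckoned gain is nil. Extra partner (epsilon) brings 0.550 equiv, reckoned to be worth 28 points.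

The straight line may carry an error, because the last reading of the grey run stands 1.8 points above the one before it, so that run may not have reached its level. Should it climb by that step once more, the reckoned gain falls to 25 points, so epsilon remains the choice of this reckoning.

The forecast, which parts from this reckoning on the best move, gives 40% now, 40% after gamma, 40.3% after alpha and none as best, and puts the stop of the product down to “either equilibrium or loss of an active species”.

The flask gives 39.9% at 15 min and epsilon as best: gamma adds 0.0054 points, alpha 0.0054 points, delta 0 points and epsilon 28 points, against the reckoned 28 points. At 15.0 min, the coupling partner of the flask stands at 0.0097% of its charge.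

    coupling partner + intermediate B → intermediate C (k = 1.13 /M/s)
    substrate ⇌ intermediate B (K = 0.730, k = 0.0265 /s)
    substrate + coupling partner → intermediate A (k = 1.84 /M/s)
    coupling partner + intermediate A → product (k = 3.24 /M/s)
    intermediate C ⇌ intermediate D (K = 1.70, k = 0.201 /s)

The neighbouring flask charged with 4.40 equiv of partner keeps 58% of it at 15 min, so it has spent 1.83 equiv. That is 0.735 equiv above the charge of the asked flask, and at the marginal yield this is worth 37 points, which reckons the neighbour at 76.6%. The neighbouring flask gives 83.5%, with 0% of its substrate left.

(The readings come from a simulation with made-up constants.)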